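**Plan**
- The target is the flavonol 3,5,7,3',5'-pentahydroxy-8,4'-dimethoxyflavone. Retrosynthesis removes five benzyl ethers, then cuts the acyl–arene bond C4–C4a of the pyranone, then the vinyl ether bond O1–C2, then the C2–C3 bond of a β-keto ester.
- Forward: the ring A phenol 7 and the ring B enol triflate 14 are made separately and joined at O1–C2. Ring C is closed last by intramolecular Friedel–Crafts acylation, and hydrogenolysis finishes the route.
- Enabling feature: on ring A one carbon ortho to O1 is C8 and carries the methoxy group. The only free ortho carbon is C4a, activated ortho by the C5 oxygen and para by the C7 oxygen, so an acyl carbon held through O1–C2=C3 can close ring C only to the 8-methoxy isomer.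
- Stereochemistry: the target has no stereocentre and no stereogenic axis. The only stereo-element on the way is the C2=C3 geometry of 14–17, which ends inside the aromatic pyranone.

Key step: step 12

Assumption 1: the target is achiral, so "single enantiomer" is taken to mean the one constitution drawn; nothing has to be induced or resolved.
Assumption 2: salts formed by deprotonating a numbered compound (phenoxides, enolates, carboxylates) are treated as that compound and are not numbered separately.

**Route**

Step 1
Reactants: 1 2,4,6-trihydroxybenzaldehyde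
Product: 2 2,4-bis(benzyloxy)-6-hydroxybenzaldehyde
Conditions: BnBr (2.1 equiv), K2CO3, DMF, rt
Reagents that add atoms: benzyl bromide, BrCc1ccccc1
Why: Partial Williamson etherification under chelation control, in which the 4-OH and one ortho OH are benzylated while the remaining ortho OH, hydrogen-bonded to the formyl group, is much less nucleophilic and should stay free.

Step 2
Reactants: 2 2,4-bis(benzyloxy)-6-hydroxybenzaldehyde
Product: 3 2,4-bis(benzyloxy)-6-(methoxymethoxy)benzaldehyde
Conditions: NaH, DMF, 0 °C; MOMCl, 0 °C → rt
Reagents that add atoms: chloromethyl methyl ether, COCCl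
Why: Williamson-type O-alkylation of the sodium phenoxide masks, as an acetal orthogonal to benzyl and methyl, the one oxygen that must later be freed alone to become O1.

Step 3
Reactants: 3 2,4-bis(benzyloxy)-6-(methoxymethoxy)benzaldehyde
Product: 5 2,4-bis(benzyloxy)-6-(methoxymethoxy)phenol, via aryl formate 4 (not isolated)
Conditions: mCPBA, CH2Cl2, 0 °C → rt; aq. Na2S2O3/NaHCO3 wash; then K2CO3 (cat.), MeOH, rt
Reagents that add atoms: 3-chloroperoxybenzoic acid (mCPBA), OOC(=O)c1cccc(Cl)c1
Why: Baeyer–Villiger (Dakin-type) oxidation, in which the electron-rich 2,4,6-trioxygenated aryl group migrates in preference to hydride in the Criegee adduct and the resulting formate is cleaved by mild methanolysis, conditions that leave MOM and benzyl ethers intact.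

Step 4
Reactants: 5 2,4-bis(benzyloxy)-6-(methoxymethoxy)phenol
Product: 6 1,5-bis(benzyloxy)-2-methoxy-3-(methoxymethoxy)benzene
Conditions: MeI, K2CO3, DMF, rt
Reagents that add atoms: iodomethane, CI
Why: Williamson methylation of the only free phenol installs the future 8-methoxy group on the oxygen that replaced the formyl carbon.

Step 5
Reactants: 6 1,5-bis(benzyloxy)-2-methoxy-3-(methoxymethoxy)benzene
Product: 7 3,5-bis(benzyloxy)-2-methoxyphenol
Conditions: conc. HCl (cat.), MeOH/THF, 50 °C
Reagents that add atoms: none
Why: Acid-catalysed acetal exchange with methanol removes the MOM group as dimethoxymethane, while aryl benzyl and methyl ethers are stable to dilute acid at this temperature.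

Step 6
Reactants: 8 3,5-dihydroxy-4-methoxybenzoic acid (4-O-methylgallic acid)
Product: 9 benzyl 3,5-bis(benzyloxy)-4-methoxybenzoate
Conditions: BnBr (3.3 equiv), K2CO3, DMF, 60 °C
Reagents that add atoms: benzyl bromide, BrCc1ccccc1
Why: Exhaustive Williamson alkylation of both phenoxides and the carboxylate, a routine protection of hydroxybenzoic acids.

Step 7
Reactants: 9 benzyl 3,5-bis(benzyloxy)-4-methoxybenzoate
Product: 10 3,5-bis(benzyloxy)-4-methoxybenzoic acid
Conditions: NaOH, THF/MeOH/H2O, 60 °C; then 1 M HCl
Reagents that add atoms: sodium hydroxide, [Na+].[OH-]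
Why: Saponification of the benzyl ester by acyl–oxygen cleavage, to which aryl benzyl and methyl ethers are inert.

Step 8
Reactants: 10 3,5-bis(benzyloxy)-4-methoxybenzoic acid; 11 ethyl 2-(benzyloxy)acetate
Product: 13 ethyl 2-(benzyloxy)-3-[3,5-bis(benzyloxy)-4-methoxyphenyl]-3-oxopropanoate (racemic at C2), via aroyl chloride 12 (not isolated)
Conditions: 10, (COCl)2, DMF (cat.), CH2Cl2, 0 °C → rt, evaporate; 11 (2.2 equiv), LiHMDS (2.2 equiv), THF, −78 °C, then 12 in THF added slowly, −78 °C; aq. NH4Cl
Reagents that add atoms: none
Why: Crossed Claisen acylation of a glycolate ester lithium enolate by an acid chloride, run with two equivalents of enolate and inverse addition because the β-keto ester is deprotonated as it forms, which keeps the acid chloride from meeting it in excess.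

Step 9
Reactants: 13 ethyl 2-(benzyloxy)-3-[3,5-bis(benzyloxy)-4-methoxyphenyl]-3-oxopropanoate
Product: 14 ethyl (E)-2-(benzyloxy)-3-[3,5-bis(benzyloxy)-4-methoxyphenyl]-3-{[(trifluoromethyl)sulfonyl]oxy}acrylate (triflate oxygen cis to the ester)
Conditions: NaH, CH2Cl2, 0 °C; Tf2O, −78 → 0 °C
Reagents that add atoms: trifluoromethanesulfonic anhydride, O=S(=O)(OS(=O)(=O)C(F)(F)F)C(F)(F)F
Why: O-sulfonylation of the β-keto ester enolate, which can enolise in one direction only; the chelated sodium enolate should place the triflate cis to the ester, which is the E descriptor here because the α-substituent is oxygen.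

Step 10
Reactants: 14 the enol triflate; 7 3,5-bis(benzyloxy)-2-methoxyphenol
Product: 15 ethyl (E)-2-(benzyloxy)-3-[3,5-bis(benzyloxy)-2-methoxyphenoxy]-3-[3,5-bis(benzyloxy)-4-methoxyphenyl]acrylate (aryloxy group cis to the ester)
Conditions: Cs2CO3, DMF, 0 °C → rt
Reagents that add atoms: none
Why: Nucleophilic vinylic substitution (addition–elimination) of a β-sulfonyloxy acrylate by a phenoxide, the vinylogous counterpart of transesterification and the same bond construction as the classical β-chlorocinnamate–phenoxide route to β-aryloxycinnamates; retention is expected, the substrate cannot eliminate to an alkyne because C2 is fully substituted, and the geometry is in any case not critical for step 12.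

Step 11
Reactants: 15 the ethyl β-aryloxyacrylate
Product: 16 (E)-2-(benzyloxy)-3-[3,5-bis(benzyloxy)-2-methoxyphenoxy]-3-[3,5-bis(benzyloxy)-4-methoxyphenyl]acrylic acid
Conditions: LiOH·H2O, THF/MeOH/H2O, rt → 40 °C; then 1 M HCl to pH 3, 0 °C
Reagents that add atoms: lithium hydroxide, [Li+].[OH-]
Why: Saponification of the ethyl ester, activated inductively by the α-alkoxy group, as is done classically on β-aryloxycinnamic esters; the fully substituted β-carbon is shielded against conjugate attack that would expel the phenoxide.

Step 12
Reactants: 16 the β-aryloxy-α-benzyloxycinnamic acid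
Product: 18 3,5,7-tris(benzyloxy)-2-[3,5-bis(benzyloxy)-4-methoxyphenyl]-8-methoxy-4H-chromen-4-one, via mixed trifluoroacetic anhydride 17 (not isolated)
Conditions: TFAA (1.2 equiv), CH2Cl2, 0 °C → rt
Reagents that add atoms: none
Why: Trifluoroacetic anhydride converts the acid into mixed anhydride 17, whose acyl carbon (an acylium ion stabilised by the β-aryloxy oxygen) is attacked by the arene carbon ortho to O1, and loss of trifluoroacetate and of the ring proton from the Wheland intermediate gives the pyran-4-one. The closest known reaction type is the intramolecular Friedel–Crafts acylation of β-aryloxycinnamic acids to flavones (Ruhemann-type chromone synthesis), run here with the mild TFAA activation used for aryloxy acids of electron-rich arenes so that the benzyl ethers should survive. The single new ring is six-membered and closes by a 6-exo-trig electrophilic aromatic substitution (carbonyl oxygen exocyclic) that forms C4–C4a. No stereocentre is created. The step needs regioselectivity (8-methoxy and not 6-methoxy isomer, ring A and not ring B, ring closure and not trifluoroacetylation of C6 by the reagent): O1 was fixed in step 10 and its only free ortho carbon is the future C4a, activated ortho by the C5 ether and para by the C7 ether; carboxyl and aryloxy groups are cis in the (E)-acid, and since the C2–C3 bond of the acylium ion has single-bond character any (Z)-material can rotate into the reactive geometry, where six-ring closure onto ring A should outrun the strained five-ring closure onto ring B; a slight excess of TFAA at 0 °C keeps the bimolecular side reaction from competing.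

Step 13
Reactants: 18 the penta-O-benzyl flavonol
Product: 19 3,5,7-trihydroxy-2-(3,5-dihydroxy-4-methoxyphenyl)-8-methoxy-4H-chromen-4-one (target)
Conditions: H2 (1 atm), 10% Pd/C, THF/MeOH, rt
Reagents that add atoms: none
Why: Palladium-catalysed hydrogenolysis cleaves the five benzyl ethers (O3, O5, O7, O3', O5') at once, while the tetrasubstituted C2=C3 bond of the chromone and the two aryl methyl ethers are not touched at ambient pressure and temperature.

**Compound list**

1 | 2,4,6-trihydroxybenzaldehyde | O=Cc1c(O)cc(O)cc1O | starting material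
2 | 2,4-bis(benzyloxy)-6-hydroxybenzaldehyde | O=Cc1c(O)cc(OCc2ccccc2)cc1OCc1ccccc1 | intermediate
3 | 2,4-bis(benzyloxy)-6-(methoxymethoxy)benzaldehyde | O=Cc1c(OCOC)cc(OCc2ccccc2)cc1OCc1ccccc1 | intermediate
4 | 2,4-bis(benzyloxy)-6-(methoxymethoxy)phenyl formate | O=COc1c(OCOC)cc(OCc2ccccc2)cc1OCc1ccccc1 | intermediate (not isolated)
5 | 2,4-bis(benzyloxy)-6-(methoxymethoxy)phenol | Oc1c(OCOC)cc(OCc2ccccc2)cc1OCc1ccccc1 | intermediate
6 | 1,5-bis(benzyloxy)-2-methoxy-3-(methoxymethoxy)benzene | COc1c(OCOC)cc(OCc2ccccc2)cc1OCc1ccccc1 | intermediate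
7 | 3,5-bis(benzyloxy)-2-methoxyphenol | COc1c(O)cc(OCc2ccccc2)cc1OCc1ccccc1 | intermediate
8 | 3,5-dihydroxy-4-methoxybenzoic acid (4-O-methylgallic acid) | COc1c(O)cc(C(=O)O)cc1O | starting material
9 | benzyl 3,5-bis(benzyloxy)-4-methoxybenzoate | COc1c(OCc2ccccc2)cc(C(=O)OCc2ccccc2)cc1OCc1ccccc1 | intermediate
10 | 3,5-bis(benzyloxy)-4-methoxybenzoic acid | COc1c(OCc2ccccc2)cc(C(=O)O)cc1OCc1ccccc1 | intermediate
11 | ethyl 2-(benzyloxy)acetate | CCOC(=O)COCc1ccccc1 | starting material
12 | 3,5-bis(benzyloxy)-4-methoxybenzoyl chloride | COc1c(OCc2ccccc2)cc(C(Cl)=O)cc1OCc1ccccc1 | intermediate (not isolated)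
13 | ethyl 2-(benzyloxy)-3-[3,5-bis(benzyloxy)-4-methoxyphenyl]-3-oxopropanoate (racemic) | CCOC(=O)C(OCc1ccccc1)C(=O)c1cc(OCc2ccccc2)c(OC)c(OCc2ccccc2)c1 | intermediate
14 | ethyl (E)-2-(benzyloxy)-3-[3,5-bis(benzyloxy)-4-methoxyphenyl]-3-{[(trifluoromethyl)sulfonyl]oxy}acrylate | CCOC(=O)/C(OCc1ccccc1)=C(\OS(=O)(=O)C(F)(F)F)c1cc(OCc2ccccc2)c(OC)c(OCc2ccccc2)c1 | intermediate
15 | ethyl (E)-2-(benzyloxy)-3-[3,5-bis(benzyloxy)-2-methoxyphenoxy]-3-[3,5-bis(benzyloxy)-4-methoxyphenyl]acrylate | CCOC(=O)/C(OCc1ccccc1)=C(\Oc1cc(OCc2ccccc2)cc(OCc2ccccc2)c1OC)c1cc(OCc2ccccc2)c(OC)c(OCc2ccccc2)c1 | intermediate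
16 | (E)-2-(benzyloxy)-3-[3,5-bis(benzyloxy)-2-methoxyphenoxy]-3-[3,5-bis(benzyloxy)-4-methoxyphenyl]acrylic acid | OC(=O)/C(OCc1ccccc1)=C(\Oc1cc(OCc2ccccc2)cc(OCc2ccccc2)c1OC)c1cc(OCc2ccccc2)c(OC)c(OCc2ccccc2)c1 | intermediate
17 | (E)-2-(benzyloxy)-3-[3,5-bis(benzyloxy)-2-methoxyphenoxy]-3-[3,5-bis(benzyloxy)-4-methoxyphenyl]acrylic trifluoroacetic anhydride | O=C(OC(=O)C(F)(F)F)/C(OCc1ccccc1)=C(\Oc1cc(OCc2ccccc2)cc(OCc2ccccc2)c1OC)c1cc(OCc2ccccc2)c(OC)c(OCc2ccccc2)c1 | intermediate (not isolated)
18 | 3,5,7-tris(benzyloxy)-2-[3,5-bis(benzyloxy)-4-methoxyphenyl]-8-methoxy-4H-chromen-4-one | COc1c(OCc2ccccc2)cc(-c2oc3c(OC)c(OCc4ccccc4)cc(OCc4ccccc4)c3c(=O)c2OCc2ccccc2)cc1OCc1ccccc1 | intermediate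
19 | 3,5,7-trihydroxy-2-(3,5-dihydroxy-4-methoxyphenyl)-8-methoxy-4H-chromen-4-one | COc1c(O)cc(-c2oc3c(OC)c(O)cc(O)c3c(=O)c2O)cc1O | target

**Step count and risks**

Total steps: 13 (ring A branch steps 1–5, ring B branch steps 6–9, common steps 10–13).
Longest linear sequence: 9 steps (1–5, then 10–13).

Steps most likely to fail:

Step 10. The phenoxide may attack the sulfur of the triflate, which cleaves the S–O bond and returns the enolate of 13. Addition at the fully substituted β-carbon, flanked by the donor α-oxygen, may also be too slow to compete. The fallback sets out from 14 and 7 and joins them by palladium-catalysed C–O cross-coupling of the vinyl triflate with the phenol (Pd2(dba)3, a bulky di-tert-butylbiarylphosphine, K3PO4, toluene, 80 °C). The bond then arises by oxidative addition at C–OTf and C–O reductive elimination, with little free phenoxide in solution, and the fallback comes back to the route at 15. It makes no new compound (F0).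

Step 12. The trifluoroacetic acid set free may cleave or shift benzyl groups on the electron-rich ring A, above all the ether peri to the new carbonyl, and the reagent may trifluoroacetylate the ring in competition with ring closure. The fallback sets out from 16, which is converted under neutral conditions with 1-chloro-N,N,2-trimethylprop-1-en-1-amine in CH2Cl2 at 0 °C into (E)-2-(benzyloxy)-3-[3,5-bis(benzyloxy)-2-methoxyphenoxy]-3-[3,5-bis(benzyloxy)-4-methoxyphenyl]acryloyl chloride F1. Chloride abstraction with AgOTf in the presence of 2,6-di-tert-butyl-4-methylpyridine at −40 °C then generates the acylating species without free acid and forms the same C4–C4a bond. The fallback comes back to the route at 18.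

Step 8. The product enolate may be acylated a second time (at O or C) by the very reactive acid chloride, and the glycolate enolate may condense with itself while acylation is slow. The fallback sets out from 10, which is converted with 1,1'-carbonyldiimidazole and N,O-dimethylhydroxylamine hydrochloride into 3,5-bis(benzyloxy)-N,4-dimethoxy-N-methylbenzamide F2. Addition of the lithium enolate of 11 (LiHMDS, THF, −78 °C, about one equivalent) gives a chelated tetrahedral adduct that releases the ketone only on work-up, so over-acylation is excluded. The fallback comes back to the route at 13.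

**Further compounds**

F0 | step 10 | none | none
F1 | step 12 | (E)-2-(benzyloxy)-3-[3,5-bis(benzyloxy)-2-methoxyphenoxy]-3-[3,5-bis(benzyloxy)-4-methoxyphenyl]acryloyl chloride | ClC(=O)/C(OCc1ccccc1)=C(\Oc1cc(OCc2ccccc2)cc(OCc2ccccc2)c1OC)c1cc(OCc2ccccc2)c(OC)c(OCc2ccccc2)c1
F2 | step 8 | 3,5-bis(benzyloxy)-N,4-dimethoxy-N-methylbenzamide | CON(C)C(=O)c1cc(OCc2ccccc2)c(OC)c(OCc2ccccc2)c1
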